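**Retrosynthetic overview** (flavanone numbering: O1, C2, C3, C4, C4a, C5–C8, C8a)

- Ring C is cut at the aryl ether bond O1–C8a. C8a is the ring-A carbon lying between prenyl-bearing C8 and C4a, and O1 sits on the only stereocentre, C2. The C2–O1 bond can therefore be made early as an (S)-carbinol and is never broken afterwards.
- The cyclisation substrate is a 1,3-diarylpropane with C8a as an aryl triflate, C4 masked as a silyl ether and C2 as the free (S)-alcohol. No enone or chalcone occurs at any stage. C4=O and the two phenols are released only after ring closure.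
- The C3–C4 bond comes from an aldol addition of 6-acetyl-2,2-dimethylchroman to the triflated, bis-MOM 3-prenylphloroglucinaldehyde. C2 is set by catalyst-controlled transfer hydrogenation of the aryl ketone.
- Ring order: ring A, ring B and the dimethylpyran ring are bought, and ring C is the only ring formed (step 7).

Key step: step 7

Remark on C4: the aldol carbinol carbon (future C4) is deliberately left uncontrolled, so 8 and 9 are racemates and 10, 11 and 12 are each an unseparated pair of C4 epimers with uniform S configuration at the future C2 (10 = (1R,3S) + (1S,3S); 11 = (2S,4R) + (2S,4S)); their SMILES leave this one centre open, and step 9 removes it.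

Remark on supply: 6-acetyl-2,2-dimethylchroman is taken as a catalogue compound.

**Step 1**
Reactants: 1 2,4,6-trihydroxybenzaldehyde; 2 prenyl bromide
Product: 3 2,4,6-trihydroxy-3-(3-methylbut-2-en-1-yl)benzaldehyde
Conditions: KOH (1.0 equiv), H2O, 0 °C → rt, 2 as limiting reagent
Reagents that add atoms: none
Why: C-alkylation of an ambident phloroglucinol phenoxide (vinylogous enolate alkylation): in water the phenoxide oxygens are hydrogen-bond solvated, so the soft allylic bromide should be taken up at ring carbon (C3 and C5 are equivalent), and keeping 2 as the limiting reagent holds back double prenylation.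

**Step 2**
Reactants: 3 2,4,6-trihydroxy-3-(3-methylbut-2-en-1-yl)benzaldehyde
Product: 4 2-hydroxy-4,6-bis(methoxymethoxy)-3-(3-methylbut-2-en-1-yl)benzaldehyde
Conditions: MOMCl (2.1 equiv), i-Pr2NEt, CH2Cl2, 0 °C
Reagents that add atoms: chloromethyl methyl ether, COCCl
Why: MOM ether formation (O-alkylation of phenols): the unchelated 4-OH reacts first, and of the two formyl-chelated hydroxyls the open 6-OH should be etherified in preference to the 2-OH wedged between formyl and prenyl, the pattern familiar from partial O-alkylation of 3-alkylated acylphloroglucinols, which leaves free exactly the oxygen that is to become the leaving group on C8a.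

**Step 3**
Reactants: 4 2-hydroxy-4,6-bis(methoxymethoxy)-3-(3-methylbut-2-en-1-yl)benzaldehyde
Product: 5 2-formyl-3,5-bis(methoxymethoxy)-6-(3-methylbut-2-en-1-yl)phenyl trifluoromethanesulfonate
Conditions: Tf2O, pyridine, CH2Cl2, −20 → 0 °C
Reagents that add atoms: trifluoromethanesulfonic anhydride, O=S(=O)(OS(=O)(=O)C(F)(F)F)C(F)(F)F
Why: O-sulfonylation of a phenol with triflic anhydride: pyridine breaks the chelate and binds the triflic acid released, so the MOM acetals, the aldehyde and the prenyl alkene should stay untouched at low temperature.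

**Step 4**
Reactants: 6 6-acetyl-2,2-dimethylchroman; 5 2-formyl-3,5-bis(methoxymethoxy)-6-(3-methylbut-2-en-1-yl)phenyl trifluoromethanesulfonate
Product: 8 rac-2-[3-(2,2-dimethylchroman-6-yl)-1-hydroxy-3-oxopropyl]-3,5-bis(methoxymethoxy)-6-prenylphenyl triflate, via lithium enolate 7 (not isolated)
Conditions: LDA (commercial solution), THF, −78 °C; then 5, −78 °C; AcOH/THF quench at −78 °C
Reagents that add atoms: none
Why: Directed aldol addition of a preformed lithium enolate to a non-enolisable aldehyde: carbonyl addition at −78 °C is much faster than attack at the sulfonate sulfur, the cold acidic quench forestalls retro-aldol, dehydration and triflyl transfer to the new alkoxide, and the new carbinol carbon (future C4) is formed as a racemate on purpose because step 9 turns it into C=O.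

**Step 5**
Reactants: 8 rac-aldol triflate
Product: 9 rac-2-[1-(tert-butyldimethylsilyloxy)-3-(2,2-dimethylchroman-6-yl)-3-oxopropyl]-3,5-bis(methoxymethoxy)-6-prenylphenyl triflate
Conditions: TBSOTf (1.2 equiv), 2,6-lutidine, CH2Cl2, −78 → −20 °C
Reagents that add atoms: tert-butyldimethylsilyl trifluoromethanesulfonate, CC(C)(C)[Si](C)(C)OS(=O)(=O)C(F)(F)F
Why: Silylation of a hindered secondary alcohol with a silyl triflate and a non-nucleophilic pyridine base: the medium is too weakly basic for β-elimination or retro-aldol, a small excess at low temperature leaves the MOM acetals and the ketone alone, and the silyl ether keeps the C4 oxygen away from palladium in step 7.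

**Step 6**
Reactants: 9 rac-silyloxy ketone triflate
Product: 10 2-[(3S)-1-(tert-butyldimethylsilyloxy)-3-(2,2-dimethylchroman-6-yl)-3-hydroxypropyl]-3,5-bis(methoxymethoxy)-6-prenylphenyl triflate (both C1 epimers: (1R,3S) and (1S,3S))
Conditions: RuCl[(S,S)-TsDPEN](p-cymene) (3 mol %), HCO2H–Et3N (5:2), CH2Cl2, 30 °C, to full conversion
Reagents that add atoms: none
Why: Noyori–Ikariya asymmetric transfer hydrogenation of an aryl alkyl ketone: the Ru–H/N–H pair of the (S,S)-catalyst passes hydride and proton to the carbonyl through a six-membered outer-sphere transition state in which the electron-rich chroman ring lies under the η6-arene (CH/π contact), so hydride should reach the Re face and the new carbinol (future C2) should be S in both enantiomers of 9, whose silyloxy centre is remote and non-coordinating, while formate makes the reduction irreversible and alkene, triflate, MOM and TBS groups are not addressed.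

**Step 7**
Reactants: 10 (3S)-carbinol triflate (both C1 epimers)
Product: 11 (2S)-4-(tert-butyldimethylsilyloxy)-2-(2,2-dimethylchroman-6-yl)-5,7-bis(methoxymethoxy)-8-prenylchroman (both C4 epimers: (2S,4R) and (2S,4S))
Conditions: RockPhos Pd G3 (10 mol %), Cs2CO3, 4 Å MS, PhMe, 90 °C
Reagents that add atoms: none
Why: Pd(0) carrying the bulky biaryl di-tert-butylphosphine inserts into the C8a–OTf bond, carbonate removes the proton of the palladium-bound (S)-carbinol, and C–O reductive elimination from the seven-membered oxapalladacycle (Pd, C8a, C4a, C4, C3, C2, O) forges O1–C8a. The closest known reaction type is the intramolecular Buchwald–Hartwig etherification of aryl (pseudo)halides that carry a secondary alcohol in the side chain, a route to chromans that leaves an existing carbinol centre intact. Ring C closes as a six-membered ring in a formal 6-exo mode at the sp2 carbon C8a, the triflate leaving outside the new ring. No stereocentre is made: C2 stays S because only its O–H bond reacts and its C–O bond is never broken, so the ionisation open to a para-alkoxybenzylic carbon has no chance to operate, and the open C4 centre is a spectator. The step needs reductive elimination to outrun β-hydride loss from C2–H, and this is secured by the two ortho substituents on C8a together with the ligand bulk, which squeeze aryl and alkoxide together, and by the lower ligand ring, which occupies the site that β-hydride elimination would need. It also needs the right oxygen and an intact triflate: the C4 oxygen is silylated and the C5 and C7 oxygens are MOM ethers, both MOM-oxy groups are meta to C8a and so do not slow oxidative addition by resonance, and dry, barely soluble Cs2CO3 in toluene keeps free alkoxide so low that S–O cleavage and O-to-O silyl migration should stay minor.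

**Step 8**
Reactants: 11 (2S)-4-silyloxyflavan (both C4 epimers)
Product: 12 (2S)-2-(2,2-dimethylchroman-6-yl)-5,7-bis(methoxymethoxy)-8-prenylchroman-4-ol (both C4 epimers)
Conditions: TBAF, THF, 0 °C → rt
Reagents that add atoms: none
Why: Fluoride-induced desilylation driven by the Si–F bond: flavan 11 holds no carbonyl, so C2–H is not acidic and ring C cannot open, and MOM ethers and the alkene are inert to fluoride.

**Step 9**
Reactants: 12 (2S)-flavan-4-ol (both C4 epimers)
Product: 13 (2S)-2-(2,2-dimethylchroman-6-yl)-5,7-bis(methoxymethoxy)-8-prenylchroman-4-one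
Conditions: DMP, NaHCO3, CH2Cl2, 0 °C → rt
Reagents that add atoms: none
Why: Dess–Martin oxidation of a benzylic secondary alcohol: both C4 epimers converge on one ketone, the near-neutral buffered medium avoids the retro-oxa-Michael opening to the chalcone that would racemise C2, and the electron-rich arenes and the prenyl alkene are not attacked by the periodinane.

**Step 10**
Reactants: 13 (2S)-bis-MOM flavanone
Product: 14 euchrenone a16, (2S)-2-(2,2-dimethylchroman-6-yl)-5,7-dihydroxy-8-prenylchroman-4-one
Conditions: HCl (1.25 M in MeOH), 0 °C → rt; work-up with pH 6–7 phosphate buffer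
Reagents that add atoms: none
Why: Acid-catalysed transacetalisation of the two aryl MOM ethers to methanol: the C5 acetal peri to the carbonyl goes first and the C7 acetal follows, and at or below room temperature dilute methanolic HCl should neither add the 7-OH across the prenyl alkene nor open ring C, so the (2S) centre is kept as long as the work-up stays at or below pH 7.

**Compound list**

1 | 2,4,6-trihydroxybenzaldehyde | O=Cc1c(O)cc(O)cc1O | starting material
2 | prenyl bromide (1-bromo-3-methylbut-2-ene) | CC(C)=CCBr | starting material
3 | 2,4,6-trihydroxy-3-(3-methylbut-2-en-1-yl)benzaldehyde | CC(C)=CCc1c(O)cc(O)c(C=O)c1O | intermediate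
4 | 2-hydroxy-4,6-bis(methoxymethoxy)-3-(3-methylbut-2-en-1-yl)benzaldehyde | CC(C)=CCc1c(OCOC)cc(OCOC)c(C=O)c1O | intermediate
5 | 2-formyl-3,5-bis(methoxymethoxy)-6-(3-methylbut-2-en-1-yl)phenyl trifluoromethanesulfonate | CC(C)=CCc1c(OCOC)cc(OCOC)c(C=O)c1OS(=O)(=O)C(F)(F)F | intermediate
6 | 6-acetyl-2,2-dimethylchroman | CC(=O)c1ccc2c(c1)CCC(C)(C)O2 | starting material
7 | lithium enolate of 6 (not isolated) | [Li+].[O-]C(=C)c1ccc2c(c1)CCC(C)(C)O2 | intermediate
8 | rac-2-[3-(2,2-dimethylchroman-6-yl)-1-hydroxy-3-oxopropyl]-3,5-bis(methoxymethoxy)-6-prenylphenyl triflate | CC(C)=CCc1c(OCOC)cc(OCOC)c(C(O)CC(=O)c2ccc3c(c2)CCC(C)(C)O3)c1OS(=O)(=O)C(F)(F)F | intermediate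
9 | rac-2-[1-(tert-butyldimethylsilyloxy)-3-(2,2-dimethylchroman-6-yl)-3-oxopropyl]-3,5-bis(methoxymethoxy)-6-prenylphenyl triflate | CC(C)=CCc1c(OCOC)cc(OCOC)c(C(O[Si](C)(C)C(C)(C)C)CC(=O)c2ccc3c(c2)CCC(C)(C)O3)c1OS(=O)(=O)C(F)(F)F | intermediate
10 | 2-[(3S)-1-(tert-butyldimethylsilyloxy)-3-(2,2-dimethylchroman-6-yl)-3-hydroxypropyl]-3,5-bis(methoxymethoxy)-6-prenylphenyl triflate, (1R,3S) and (1S,3S) epimers together | CC(C)=CCc1c(OCOC)cc(OCOC)c(C(O[Si](C)(C)C(C)(C)C)C[C@H](O)c2ccc3c(c2)CCC(C)(C)O3)c1OS(=O)(=O)C(F)(F)F | intermediate
11 | (2S)-4-(tert-butyldimethylsilyloxy)-2-(2,2-dimethylchroman-6-yl)-5,7-bis(methoxymethoxy)-8-prenylchroman, (2S,4R) and (2S,4S) epimers together | CC(C)=CCc1c(OCOC)cc(OCOC)c2c1O[C@H](c1ccc3c(c1)CCC(C)(C)O3)CC2O[Si](C)(C)C(C)(C)C | intermediate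
12 | (2S)-2-(2,2-dimethylchroman-6-yl)-5,7-bis(methoxymethoxy)-8-prenylchroman-4-ol, both C4 epimers together | CC(C)=CCc1c(OCOC)cc(OCOC)c2c1O[C@H](c1ccc3c(c1)CCC(C)(C)O3)CC2O | intermediate
13 | (2S)-2-(2,2-dimethylchroman-6-yl)-5,7-bis(methoxymethoxy)-8-prenylchroman-4-one | CC(C)=CCc1c(OCOC)cc(OCOC)c2c1O[C@H](c1ccc3c(c1)CCC(C)(C)O3)CC2=O | intermediate
14 | euchrenone a16, (2S)-2-(2,2-dimethylchroman-6-yl)-5,7-dihydroxy-8-prenylchroman-4-one | CC(C)=CCc1c(O)cc(O)c2c1O[C@H](c1ccc3c(c1)CCC(C)(C)O3)CC2=O | target

**Total step count:** 10
**Longest linear sequence:** 10 steps (1 → 14); ketone 6 enters at step 4.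

**Steps most likely to fail**

**(a) Step 7.** Several processes could defeat the ring closure:
- Oxidative addition into the doubly ortho-flanked C8a–O bond may be too slow.
- β-Hydride elimination at the palladium alkoxide could then take over, oxidising the carbinol back to the ketone with hydrodetriflation of the arene.
- S–O cleavage of the triflate or base-induced O-to-O silyl migration could also compete.
- One C4 epimer may close more slowly than the other.

The fallback sets out from 9 and comes back at 11. It closes ring C at the C2–O1 bond by SN2 displacement instead. Ketone 9 is reduced as in step 6 but with the (R,R)-catalyst, to give the (3R)-carbinol triflate F1. Aqueous Et4NOH in dioxane at rt cleaves the sulfonate at sulfur and gives the C8a phenol F2. Mitsunobu cyclodehydration (PPh3, DIAD, toluene, 0 °C) then displaces the activated (R)-carbinol oxygen with inversion and should deliver the (2S)-flavan 11. This is established flavan chemistry. Its cost is possible partial ionisation at the para-alkoxybenzylic carbon, to be held down by low temperature and a non-polar solvent.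

**(b) Step 4.** Three processes are of concern:
- reversal of the addition to the hindered, donor-substituted aldehyde;
- loss of water from the aldol on work-up;
- transfer of the triflyl group to the neighbouring lithium alkoxide.

The fallback sets out from 5 and comes back at 9. The C3–C4 bond is made with a more reactive, less reversible amide enolate, and the aryl ketone is built afterwards. The lithium enolate of N-methoxy-N-methylacetamide F3 (LDA, THF, −78 °C) is added to aldehyde 5 to give the racemic β-hydroxy Weinreb amide F4. This is silylated (TBSOTf, 2,6-lutidine) to the silyloxy Weinreb amide F5. (2,2-Dimethylchroman-6-yl)magnesium bromide F6, made from commercial 6-bromo-2,2-dimethylchroman and magnesium, then adds once to the amide (THF, 0 °C, stable chelate). Work-up should give ketone 9.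

**(c) Step 2.** The two chelated hydroxyls may be poorly discriminated, or over-protection to the tris-MOM ether may occur. Either would put the leaving group on the wrong carbon or waste material.

The fallback sets out from 1 and comes back at 4, and it also bypasses the direct C-prenylation of step 1. The side chain is delivered by a sigmatropic shift from the very oxygen that is to become the triflate.
- Aldehyde 1 is bis-protected (MOMCl, i-Pr2NEt) to 2-hydroxy-4,6-bis(methoxymethoxy)benzaldehyde F7. There is no site issue here because the two chelated hydroxyls are equivalent.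
- O-allylation (allyl bromide, K2CO3, DMF) gives the allyl ether F8.
- Aromatic Claisen rearrangement (N,N-diethylaniline, about 190 °C) can only deliver the allyl group to C3, the other ortho position being blocked by the formyl group. It gives 3-allyl-2-hydroxy-4,6-bis(methoxymethoxy)benzaldehyde F9.
- Cross-metathesis with 2-methyl-2-butene (Grubbs second-generation catalyst, CH2Cl2, 40 °C) converts allyl into prenyl and gives 4.

**Further compounds**

F1 | step 7 | 2-[(3R)-1-(tert-butyldimethylsilyloxy)-3-(2,2-dimethylchroman-6-yl)-3-hydroxypropyl]-3,5-bis(methoxymethoxy)-6-prenylphenyl triflate (both C1 epimers) | CC(C)=CCc1c(OCOC)cc(OCOC)c(C(O[Si](C)(C)C(C)(C)C)C[C@@H](O)c2ccc3c(c2)CCC(C)(C)O3)c1OS(=O)(=O)C(F)(F)F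
F2 | step 7 | 2-[(3R)-1-(tert-butyldimethylsilyloxy)-3-(2,2-dimethylchroman-6-yl)-3-hydroxypropyl]-3,5-bis(methoxymethoxy)-6-prenylphenol (both C1 epimers) | CC(C)=CCc1c(OCOC)cc(OCOC)c(C(O[Si](C)(C)C(C)(C)C)C[C@@H](O)c2ccc3c(c2)CCC(C)(C)O3)c1O
F3 | step 4 | lithium enolate of N-methoxy-N-methylacetamide | [Li+].[O-]C(=C)N(C)OC
F4 | step 4 | rac-2-[1-hydroxy-3-(methoxy(methyl)amino)-3-oxopropyl]-3,5-bis(methoxymethoxy)-6-prenylphenyl triflate | CC(C)=CCc1c(OCOC)cc(OCOC)c(C(O)CC(=O)N(C)OC)c1OS(=O)(=O)C(F)(F)F
F5 | step 4 | rac-2-[1-(tert-butyldimethylsilyloxy)-3-(methoxy(methyl)amino)-3-oxopropyl]-3,5-bis(methoxymethoxy)-6-prenylphenyl triflate | CC(C)=CCc1c(OCOC)cc(OCOC)c(C(O[Si](C)(C)C(C)(C)C)CC(=O)N(C)OC)c1OS(=O)(=O)C(F)(F)F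
F6 | step 4 | (2,2-dimethylchroman-6-yl)magnesium bromide | Br[Mg]c1ccc2c(c1)CCC(C)(C)O2
F7 | step 2 | 2-hydroxy-4,6-bis(methoxymethoxy)benzaldehyde | O=Cc1c(O)cc(OCOC)cc1OCOC
F8 | step 2 | 2-(allyloxy)-4,6-bis(methoxymethoxy)benzaldehyde | C=CCOc1cc(OCOC)cc(OCOC)c1C=O
F9 | step 2 | 3-allyl-2-hydroxy-4,6-bis(methoxymethoxy)benzaldehyde | C=CCc1c(OCOC)cc(OCOC)c(C=O)c1O
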